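**Strategy.** Everything rests on disconnecting the oxolane O–C9 bond together with the C10–O bond, which turns the ring and the laurate carbinol back into an acyclic (E)-C9=C10 alkene whose C6 hydroxyl lies bishomoallylic to it (chain numbered from the pentyl methyl). A rhenium(VII) syn-oxidative cyclisation then closes the 2,5-trans oxolane (O, C6–C9) and sets C9 and C10 in the threo relation in one operation, leaving C10–OH as the only free hydroxyl for lauroylation. The cyclisation substrate is (6S,7S,9E)-7-(methoxymethoxy)nonadeca-9,18-dien-6-ol, built from hexanal by syn-selective alkoxyallylboration (C6, C7) and a Julia–Kocienski olefination that installs the E alkene and the terminal vinyl chain.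

Key step: step 9

Remark: atoms are numbered C1–C19 along the chain from the pentyl methyl to the terminal alkene carbon; allyl methoxymethyl ether is treated as a catalogue chemical (otherwise one step from allyl alcohol and chloromethyl methyl ether).

**Route**

Step 1
Reactants: 1 allyl methoxymethyl ether; 2 hexanal
Product: 7 (3S,4S)-3-(methoxymethoxy)non-1-en-4-ol, via allyllithium 3 (not isolated), via lithium borate 4 (not isolated), via allylborane 5 (not isolated), via borinate 6 (not isolated)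
Conditions: 1, s-BuLi, THF, −78 °C; (+)-Ipc2BOMe [the enantiomer made from (−)-α-pinene], −78 °C; BF3·OEt2, then 2, −78 °C → rt; NaOH, H2O2, rt
Reagents that add atoms: none
Why: Brown asymmetric alkoxyallylboration, in which the kinetically formed (Z)-γ-alkoxyallylborane reacts through a chair Zimmerman–Traxler transition state so that the Z geometry gives the 6,7-syn relation and the (−)-α-pinene-derived isopinocampheyl groups direct attack to the Re face of hexanal, setting C6 and C7 both S.

Step 2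
Reactants: 7 (3S,4S)-3-(methoxymethoxy)non-1-en-4-ol
Product: 8 tert-butyl{[(3S,4S)-3-(methoxymethoxy)non-1-en-4-yl]oxy}dimethylsilane
Conditions: TBSCl, imidazole, DMAP (cat.), DMF, rt
Reagents that add atoms: tert-butyldimethylsilyl chloride, CC(C)(C)[Si](C)(C)Cl
Why: Imidazole-promoted silylation of the only free hydroxyl masks C6–OH, so that the C9 aldehyde of step 4 cannot close to a lactol and no alkoxide is present in step 7.

Step 3
Reactants: 8 tert-butyl{[(3S,4S)-3-(methoxymethoxy)non-1-en-4-yl]oxy}dimethylsilane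
Product: 10 (3S,4S)-4-{[tert-butyl(dimethyl)silyl]oxy}-3-(methoxymethoxy)nonan-1-ol, via alkylborane 9 (not isolated)
Conditions: 9-BBN, THF, 0 °C → rt; then NaOH, H2O2, 0 °C → rt
Reagents that add atoms: hydrogen peroxide, OO
Why: Anti-Markovnikov hydroboration of the monosubstituted alkene with bulky 9-BBN, followed by alkaline peroxide oxidation, places the hydroxyl on the terminal carbon (C9) without touching a stereocentre.

Step 4
Reactants: 10 (3S,4S)-4-{[tert-butyl(dimethyl)silyl]oxy}-3-(methoxymethoxy)nonan-1-ol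
Product: 11 (3S,4S)-4-{[tert-butyl(dimethyl)silyl]oxy}-3-(methoxymethoxy)nonanal
Conditions: Dess–Martin periodinane, CH2Cl2, 0 °C → rt
Reagents that add atoms: none
Why: Dess–Martin oxidation gives the aldehyde under near-neutral conditions that spare the silyl ether and the acetal and should avoid β-elimination of the C7 alkoxy group; the aldehyde is used without storage.

Step 5
Reactants: 12 dec-9-en-1-ol
Product: 13 5-(dec-9-en-1-ylsulfanyl)-1-phenyl-1H-tetrazole
Conditions: 1-phenyl-1H-tetrazole-5-thiol, PPh3, DIAD, THF, 0 °C → rt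
Reagents that add atoms: 1-phenyl-1H-tetrazole-5-thiol, Sc1nnnn1-c1ccccc1
Why: Mitsunobu thioetherification of an unhindered primary alcohol with the acidic tetrazolethiol, with the remote alkene inert.

Step 6
Reactants: 13 5-(dec-9-en-1-ylsulfanyl)-1-phenyl-1H-tetrazole
Product: 14 5-(dec-9-ene-1-sulfonyl)-1-phenyl-1H-tetrazole
Conditions: (NH4)6Mo7O24·4H2O (cat.), 30% H2O2, EtOH, 0 °C → rt
Reagents that add atoms: hydrogen peroxide, OO
Why: Molybdate-catalysed peroxide oxidation of the sulfide to the sulfone does not epoxidise an unactivated terminal alkene.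

Step 7
Reactants: 14 5-(dec-9-ene-1-sulfonyl)-1-phenyl-1H-tetrazole; 11 (3S,4S)-4-{[tert-butyl(dimethyl)silyl]oxy}-3-(methoxymethoxy)nonanal
Product: 18 tert-butyl{[(6S,7S,9E)-7-(methoxymethoxy)nonadeca-9,18-dien-6-yl]oxy}dimethylsilane, via sulfonyl carbanion 15 (not isolated), via alkoxide adduct 16 (not isolated), via sulfinate 17 (not isolated)
Conditions: 14, KHMDS, DME, −60 °C; then 11, −60 °C → rt
Reagents that add atoms: none
Why: Julia–Kocienski olefination, in which the potassium sulfonyl carbanion adds to the aldehyde, Smiles rearrangement and anti-periplanar loss of SO2 and tetrazololate follow, and the open transition state favoured by K+ in DME should give the (E)-C9=C10 alkene; any Z isomer is to be removed on silver nitrate-impregnated silica before step 9.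

Step 8
Reactants: 18 tert-butyl{[(6S,7S,9E)-7-(methoxymethoxy)nonadeca-9,18-dien-6-yl]oxy}dimethylsilane
Product: 19 (6S,7S,9E)-7-(methoxymethoxy)nonadeca-9,18-dien-6-ol
Conditions: TBAF, THF, rt
Reagents that add atoms: none
Why: Fluoride-mediated desilylation frees C6–OH while the MOM acetal and both alkenes are untouched.

Step 9
Reactants: 19 (6S,7S,9E)-7-(methoxymethoxy)nonadeca-9,18-dien-6-ol
Product: 22 (6S,7S,9R,10R)-6,9-epoxy-7-(methoxymethoxy)nonadec-18-en-10-ol, via perrhenate ester 20 (not isolated), via rhenium(V) alkoxide 21 (not isolated)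
Conditions: Re2O7 (2 equiv), 2,6-lutidine (4 equiv), CH2Cl2, 0 °C → rt; then aq NaOH/H2O2, 0 °C
Reagents that add atoms: rhenium(VII) oxide, O=[Re](=O)(=O)O[Re](=O)(=O)=O
Why: The C6 alcohol exchanges onto rhenium to give the perrhenate ester, whose alkoxide oxygen and one Re=O oxygen add suprafacially, in a formal [3+2] fashion, across C9=C10 to form O–C9 and C10–O, and the peroxide work-up hydrolyses the rhenium(V) alkoxide to the C10 alcohol. The closest known reaction type is the rhenium(VII) oxide syn-oxidative cyclisation of 5-hydroxyalkenes (bishomoallylic alcohols) to trans-2,5-disubstituted 2-(1-hydroxyalkyl)oxolanes. The oxolane closes in the 5-exo-trig mode. C9 is controlled by the C6 stereocentre, whose pentyl group sits pseudo-equatorial in the chair-like transition state and so places C10 trans to it (2,5-trans), while C10 is controlled by the E geometry of the alkene together with the syn addition (9,10-threo). The step needs π-facial selectivity at C9=C10 and chemoselectivity over the C18=C19 alkene; the first comes from C6, the second from the fact that only C9=C10 can reach the rhenium tethered at O6. Lutidine keeps the medium non-acidic and occupies free coordination sites on rhenium, so that the C7 acetal should neither ionise nor chelate.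

Step 10
Reactants: 22 (6S,7S,9R,10R)-6,9-epoxy-7-(methoxymethoxy)nonadec-18-en-10-ol; 23 dodecanoyl chloride
Product: 24 (6S,7S,9R,10R)-6,9-epoxy-7-(methoxymethoxy)nonadec-18-en-10-yl dodecanoate
Conditions: pyridine, DMAP (cat.), CH2Cl2, 0 °C → rt
Reagents that add atoms: none
Why: DMAP-catalysed acylation (nucleophilic acyl substitution) of the single free hydroxyl, at C10, proceeds with retention of configuration.

Step 11
Reactants: 24 (6S,7S,9R,10R)-6,9-epoxy-7-(methoxymethoxy)nonadec-18-en-10-yl dodecanoate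
Product: 25 (6S,7S,9R,10R)-6,9-epoxy-7-hydroxynonadec-18-en-10-yl dodecanoate
Conditions: ZnBr2, n-PrSH, CH2Cl2, 0 °C → rt
Reagents that add atoms: none
Why: Lewis acid-assisted thiolytic cleavage of the MOM acetal, in which zinc bromide activates the acetal and the thiol captures the methoxymethyl unit, is brief and mild enough to spare the C10 laurate, the oxolane and the terminal alkene.

**Compound list**

1 | allyl methoxymethyl ether [3-(methoxymethoxy)prop-1-ene] | C=CCOCOC | starting material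
2 | hexanal | CCCCCC=O | starting material
3 | [(2Z)-3-(methoxymethoxy)prop-2-en-1-yl]lithium | C(/OCOC)=C/C[Li] | intermediate (not isolated)
4 | lithium methoxy[(2Z)-3-(methoxymethoxy)prop-2-en-1-yl]bis(isopinocampheyl)borate, Ipc from (−)-α-pinene | [Li+].C(/OCOC)=C/C[B-](OC)([C@H]1C[C@H]2C[C@@H]([C@@H]1C)C2(C)C)[C@H]1C[C@H]2C[C@@H]([C@@H]1C)C2(C)C | intermediate (not isolated)
5 | [(2Z)-3-(methoxymethoxy)prop-2-en-1-yl]bis(isopinocampheyl)borane | C(/OCOC)=C/CB([C@H]1C[C@H]2C[C@@H]([C@@H]1C)C2(C)C)[C@H]1C[C@H]2C[C@@H]([C@@H]1C)C2(C)C | intermediate (not isolated)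
6 | (3S,4S)-3-(methoxymethoxy)non-1-en-4-yl bis(isopinocampheyl)borinate | C=C[C@H](OCOC)[C@H](CCCCC)OB([C@H]1C[C@H]2C[C@@H]([C@@H]1C)C2(C)C)[C@H]1C[C@H]2C[C@@H]([C@@H]1C)C2(C)C | intermediate (not isolated)
7 | (3S,4S)-3-(methoxymethoxy)non-1-en-4-ol | C=C[C@H](OCOC)[C@H](CCCCC)O | intermediate
8 | tert-butyl{[(3S,4S)-3-(methoxymethoxy)non-1-en-4-yl]oxy}dimethylsilane | C=C[C@H](OCOC)[C@H](CCCCC)O[Si](C)(C)C(C)(C)C | intermediate
9 | 9-[(3S,4S)-4-{[tert-butyl(dimethyl)silyl]oxy}-3-(methoxymethoxy)nonyl]-9-borabicyclo[3.3.1]nonane | C1CCC2CCCC1B2CC[C@H](OCOC)[C@H](CCCCC)O[Si](C)(C)C(C)(C)C | intermediate (not isolated)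
10 | (3S,4S)-4-{[tert-butyl(dimethyl)silyl]oxy}-3-(methoxymethoxy)nonan-1-ol | OCC[C@H](OCOC)[C@H](CCCCC)O[Si](C)(C)C(C)(C)C | intermediate
11 | (3S,4S)-4-{[tert-butyl(dimethyl)silyl]oxy}-3-(methoxymethoxy)nonanal | O=CC[C@H](OCOC)[C@H](CCCCC)O[Si](C)(C)C(C)(C)C | intermediate
12 | dec-9-en-1-ol | C=CCCCCCCCCO | starting material
13 | 5-(dec-9-en-1-ylsulfanyl)-1-phenyl-1H-tetrazole | C=CCCCCCCCCSc1nnnn1-c1ccccc1 | intermediate
14 | 5-(dec-9-ene-1-sulfonyl)-1-phenyl-1H-tetrazole | C=CCCCCCCCCS(=O)(=O)c1nnnn1-c1ccccc1 | intermediate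
15 | potassium 1-[(1-phenyl-1H-tetrazol-5-yl)sulfonyl]dec-9-en-1-ide | [K+].C=CCCCCCCC[CH-]S(=O)(=O)c1nnnn1-c1ccccc1 | intermediate (not isolated)
16 | potassium β-alkoxide adduct of 15 and 11 (C9 and C10 transient, configuration not specified; 6S,7S) | [K+].C=CCCCCCCCC(S(=O)(=O)c1nnnn1-c1ccccc1)C([O-])C[C@H](OCOC)[C@H](CCCCC)O[Si](C)(C)C(C)(C)C | intermediate (not isolated)
17 | potassium sulfinate formed from 16 by Smiles rearrangement (tetrazolyl now on the C9 oxygen; C9 and C10 not specified) | [K+].C=CCCCCCCCC(S(=O)[O-])C(Oc1nnnn1-c1ccccc1)C[C@H](OCOC)[C@H](CCCCC)O[Si](C)(C)C(C)(C)C | intermediate (not isolated)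
18 | tert-butyl{[(6S,7S,9E)-7-(methoxymethoxy)nonadeca-9,18-dien-6-yl]oxy}dimethylsilane | C=CCCCCCCC/C=C/C[C@H](OCOC)[C@H](CCCCC)O[Si](C)(C)C(C)(C)C | intermediate
19 | (6S,7S,9E)-7-(methoxymethoxy)nonadeca-9,18-dien-6-ol | C=CCCCCCCC/C=C/C[C@H](OCOC)[C@H](CCCCC)O | intermediate
20 | (6S,7S,9E)-7-(methoxymethoxy)nonadeca-9,18-dien-6-yl perrhenate | C=CCCCCCCC/C=C/C[C@H](OCOC)[C@H](CCCCC)O[Re](=O)(=O)=O | intermediate (not isolated)
21 | dioxorhenium(V) alkoxide of 22 (Re on the C10 oxygen, ring oxygen datively bound) | C=CCCCCCCC[C@@H](O[Re](=O)=O)[C@H]1C[C@H](OCOC)[C@H](CCCCC)O1 | intermediate (not isolated)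
22 | (6S,7S,9R,10R)-6,9-epoxy-7-(methoxymethoxy)nonadec-18-en-10-ol [(1R)-1-[(2R,4S,5S)-4-(methoxymethoxy)-5-pentyloxolan-2-yl]dec-9-en-1-ol] | C=CCCCCCCC[C@@H](O)[C@H]1C[C@H](OCOC)[C@H](CCCCC)O1 | intermediate
23 | dodecanoyl chloride (lauroyl chloride) | CCCCCCCCCCCC(=O)Cl | starting material
24 | (6S,7S,9R,10R)-6,9-epoxy-7-(methoxymethoxy)nonadec-18-en-10-yl dodecanoate | C=CCCCCCCC[C@@H](OC(=O)CCCCCCCCCCC)[C@H]1C[C@H](OCOC)[C@H](CCCCC)O1 | intermediate
25 | (6S,7S,9R,10R)-6,9-epoxy-7-hydroxynonadec-18-en-10-yl dodecanoate [(1R)-1-[(2R,4S,5S)-4-hydroxy-5-pentyloxolan-2-yl]dec-9-en-1-yl dodecanoate; CNP0219213.1] | C=CCCCCCCC[C@@H](OC(=O)CCCCCCCCCCC)[C@H]1C[C@H](O)[C@H](CCCCC)O1 | target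

**Totals**

Total step count: 11. Longest linear sequence: 9 steps (1–4, then 7–11); steps 5–6 form the two-step sulfone branch.

**Steps most likely to fail**

1. Step 9 (oxidative cyclisation).
- What may go wrong: chelation of rhenium by the C7 acetal oxygen may erode the 2,5-trans facial preference or stall the addition. Acid formed from the oxide may ionise the acetal. The secondary alcohol may be oxidised to the ketone instead of cyclising.
- Fallback: it sets out from aldehyde 11 and comes back at alcohol 22, building the ring and C10 in separate, known operations. Wittig methylenation of 11 (Ph3P=CH2, THF, 0 °C) gives tert-butyl{[(4S,5S)-4-(methoxymethoxy)dec-1-en-5-yl]oxy}dimethylsilane F1. TBAF then frees (4S,5S)-4-(methoxymethoxy)dec-1-en-5-ol F2. Cobalt(II)-catalysed aerobic oxidative cyclisation of this pent-4-en-1-ol unit (Co(modp)2, O2, t-BuOOH, i-PrOH, 55 °C; Mukaiyama oxidative cyclisation, known to favour 2,5-trans rings) should give [(2R,4S,5S)-4-(methoxymethoxy)-5-pentyloxolan-2-yl]methanol F3. Dess–Martin oxidation gives (2R,4S,5S)-4-(methoxymethoxy)-5-pentyloxolane-2-carbaldehyde F4. Chelation-controlled addition (MgBr2·OEt2, CH2Cl2/Et2O, −78 °C) of non-8-en-1-ylmagnesium bromide F5, prepared from 9-bromonon-1-ene and magnesium, should then give the threo carbinol 22.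

2. Step 7 (Julia–Kocienski olefination).
- What may go wrong: incomplete E selectivity, where every Z molecule would be carried by the syn addition into the 9,10-erythro epimer, and base-induced β-elimination of the C7 alkoxy group from the aldehyde.
- Fallback: it sets out from aldehyde 11 and comes back at diene 18, fixing the geometry by alkyne reduction. Homologation of 11 with dimethyl (1-diazo-2-oxopropyl)phosphonate (K2CO3, MeOH; Ohira–Bestmann reaction) gives tert-butyl{[(4S,5S)-4-(methoxymethoxy)dec-1-yn-5-yl]oxy}dimethylsilane F6. Deprotonation (n-BuLi, THF/DMPU, −78 °C) and alkylation with 9-bromonon-1-ene gives tert-butyl{[(6S,7S)-7-(methoxymethoxy)nonadec-18-en-9-yn-6-yl]oxy}dimethylsilane F7. Dissolving-metal reduction (Na, liquid NH3, THF, −78 → −33 °C) should give only the E alkene 18 and leave the isolated terminal alkene, the silyl ether and the acetal untouched.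

3. Step 11 (MOM cleavage beside the laurate).
- What may go wrong: Lewis acid-promoted loss or migration of the laurate, or opening of the oxolane, competing with slow cleavage of the hindered C7 acetal.
- Fallback: it sets out from alcohol 22 and comes back at target 25, by-passing 24, so that the acetal is cleaved before any ester is present and the last deprotection is oxidative and neutral. Silylation of C10–OH (TBDPSCl, imidazole, DMAP, DMF) gives tert-butyl{[(6S,7S,9R,10R)-6,9-epoxy-7-(methoxymethoxy)nonadec-18-en-10-yl]oxy}diphenylsilane F8. ZnBr2/n-PrSH then gives (6S,7S,9R,10R)-10-{[tert-butyl(diphenyl)silyl]oxy}-6,9-epoxynonadec-18-en-7-ol F9. Etherification of C7–OH (NaH, 4-methoxybenzyl chloride, TBAI, DMF) gives tert-butyl({(6S,7S,9R,10R)-6,9-epoxy-7-[(4-methoxybenzyl)oxy]nonadec-18-en-10-yl}oxy)diphenylsilane F10. TBAF gives (6S,7S,9R,10R)-6,9-epoxy-7-[(4-methoxybenzyl)oxy]nonadec-18-en-10-ol F11. Acylation with 23 (pyridine, DMAP) gives (6S,7S,9R,10R)-6,9-epoxy-7-[(4-methoxybenzyl)oxy]nonadec-18-en-10-yl dodecanoate F12. DDQ (CH2Cl2/pH 7 buffer, 0 °C) removes the PMB group to give 25.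

**Further compounds**

F1 | step 9 | tert-butyl{[(4S,5S)-4-(methoxymethoxy)dec-1-en-5-yl]oxy}dimethylsilane | C=CC[C@H](OCOC)[C@H](CCCCC)O[Si](C)(C)C(C)(C)C
F2 | step 9 | (4S,5S)-4-(methoxymethoxy)dec-1-en-5-ol | C=CC[C@H](OCOC)[C@H](CCCCC)O
F3 | step 9 | [(2R,4S,5S)-4-(methoxymethoxy)-5-pentyloxolan-2-yl]methanol | OC[C@H]1C[C@H](OCOC)[C@H](CCCCC)O1
F4 | step 9 | (2R,4S,5S)-4-(methoxymethoxy)-5-pentyloxolane-2-carbaldehyde | O=C[C@H]1C[C@H](OCOC)[C@H](CCCCC)O1
F5 | step 9 | non-8-en-1-ylmagnesium bromide | C=CCCCCCCC[Mg]Br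
F6 | step 7 | tert-butyl{[(4S,5S)-4-(methoxymethoxy)dec-1-yn-5-yl]oxy}dimethylsilane | C#CC[C@H](OCOC)[C@H](CCCCC)O[Si](C)(C)C(C)(C)C
F7 | step 7 | tert-butyl{[(6S,7S)-7-(methoxymethoxy)nonadec-18-en-9-yn-6-yl]oxy}dimethylsilane | C=CCCCCCCCC#CC[C@H](OCOC)[C@H](CCCCC)O[Si](C)(C)C(C)(C)C
F8 | step 11 | tert-butyl{[(6S,7S,9R,10R)-6,9-epoxy-7-(methoxymethoxy)nonadec-18-en-10-yl]oxy}diphenylsilane | C=CCCCCCCC[C@@H](O[Si](c1ccccc1)(c1ccccc1)C(C)(C)C)[C@H]1C[C@H](OCOC)[C@H](CCCCC)O1
F9 | step 11 | (6S,7S,9R,10R)-10-{[tert-butyl(diphenyl)silyl]oxy}-6,9-epoxynonadec-18-en-7-ol | C=CCCCCCCC[C@@H](O[Si](c1ccccc1)(c1ccccc1)C(C)(C)C)[C@H]1C[C@H](O)[C@H](CCCCC)O1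
F10 | step 11 | tert-butyl({(6S,7S,9R,10R)-6,9-epoxy-7-[(4-methoxybenzyl)oxy]nonadec-18-en-10-yl}oxy)diphenylsilane | C=CCCCCCCC[C@@H](O[Si](c1ccccc1)(c1ccccc1)C(C)(C)C)[C@H]1C[C@H](OCc2ccc(OC)cc2)[C@H](CCCCC)O1
F11 | step 11 | (6S,7S,9R,10R)-6,9-epoxy-7-[(4-methoxybenzyl)oxy]nonadec-18-en-10-ol | C=CCCCCCCC[C@@H](O)[C@H]1C[C@H](OCc2ccc(OC)cc2)[C@H](CCCCC)O1
F12 | step 11 | (6S,7S,9R,10R)-6,9-epoxy-7-[(4-methoxybenzyl)oxy]nonadec-18-en-10-yl dodecanoate | C=CCCCCCCC[C@@H](OC(=O)CCCCCCCCCCC)[C@H]1C[C@H](OCc2ccc(OC)cc2)[C@H](CCCCC)O1
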